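Delta is the cool neighbour of eta and theta: the charges and the time stay the same, and the bath gets warmer from one flask to the next.

| flask | starting material | partner | protic impurity | temperature | time |
|---|---|---|---|---|---|
| delta | 13 mM | 1.20 equiv | 2.60 mM | 25 °C | 40 s |
| eta | 13 mM | 1.20 equiv | 2.60 mM | 40 °C | 40 s |
| theta | 13 mM | 1.20 equiv | 2.60 mM | 55 °C | 40 s |

1. which of the two there is more of at the end, delta (over-reaction product / target)
2. which of the two there is more of at the end, eta (over-reaction product / target)
3. which of the two there is more of at the end, theta (over-reaction product / target)
4. final target, as a percentage of the starting material charged, in delta
5. final target, as a percentage of the starting material charged, in eta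
6. final target, as a percentage of the starting material charged, in theta

- a species is counted by the starting material in it: one homo product counts as two
- where a step has two of a species, its rate is k times that concentration squared, and two are used at each turn
- all constants are for 25 °C and move with temperature by the activation energies

In each flask starting material opens to the open intermediate while protic impurity quenches part of it, partner turns into the second intermediate, the two intermediates couple to target, and target goes on to over-reaction product. That last leg makes this a consecutive reaction, and it is the step to watch; here is the whole scheme:

    starting material → open intermediate (k1 = 0.011 s⁻¹, Ea1 = 79.0 kJ mol⁻¹)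
    partner → second intermediate (k2 = 0.031 s⁻¹, Ea2 = 75.0 kJ mol⁻¹)
    open intermediate + second intermediate → target (k3 = 1.1 L mol⁻¹ s⁻¹, Ea3 = 46.0 kJ mol⁻¹)
    2 open intermediate → homo product (k4 = 0.040 L mol⁻¹ s⁻¹, Ea4 = 67.0 kJ mol⁻¹)
    target → over-reaction product (k5 = 0.0024 s⁻¹, Ea5 = 89.0 kJ mol⁻¹)
    starting material + protic impurity → quenched substrate (k6 = 6.5 L mol⁻¹ s⁻¹, Ea6 = 42.0 kJ mol⁻¹)
    (constants at 25 °C)

Now take an odd pair of numbers. In delta, target's half-life of 4.8 min is longer than the run. In theta the Arrhenius factor lifts the loss constant to 0.0639 s⁻¹, a half-life of 10.8 s. So the run of 40 s spans 3.70 half-lives, and plain decay over that time leaves 7.76% of the target. Yet no target stands at the start. Taking second intermediate at the charge of starting material, I reckon a wait of about 12.8 s for open intermediate to couple in theta, so I expect target to keep arriving through the run.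

So replace the curve of births by its mean: let all target be born at the midpoint and age for the rest of the run, which gives exp(−kt/2). Theta then keeps 27.8%, eta 76.5% and delta 95.3%. This share, target over target plus over-reaction product, is the midpoint survival. Early births push the true share lower and late births push it higher. Delta and eta stand at more than 0.5, and theta at less than that, so you expect target ahead in the first two and over-reaction product ahead in theta. My reckoning stops here: it splits the coupled product, but it doesn't say how much couples.

The forecast names target, target and over-reaction product as the larger in delta, eta and theta, with target at 5.1%, 30.6% and 16.5%. Its ground for theta reads: “so target about 2.15 mM and over-reaction dominates”.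

The simulation gives target, target and over-reaction product as the larger, with target at 5.17% in delta, 30.5% in eta and 16.3% in theta.

Theta's share reads 23.9% against the midpoint survival of 27.8%, so its target aged somewhat past the midpoint reckoning. The step to over-reaction product is the main reason for theta's low target: with that step struck out, theta ends at 67.9% target instead of 16.3%. Delta left until 2.5 min has a midpoint survival of 83.5%, and that neighbour holds 35.7% target beside 5.94% over-reaction product, a share of 85.7%.

(The numbers of this flask were drawn at random within sensible limits; the rest is arithmetic.)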